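**Strategy.** The route rests on building ring A of the chlorinated isoflavone (C4a, C5, C6, C7, C8, C8a) last, by a benzannulation onto a monocyclic 4-pyranone that already carries the complete ether-linked genistein unit as its trimethyl ether. A 4-chloro-1,3-bis(silyloxy)diene made from methyl 4-chloroacetoacetate delivers C5–C8 together with O5, O7 and Cl8, so one operation forms C4a–C5 and C8–C8a, closes the ring and fixes chlorine at C8 without any halogenation of a phenol. The precursor is a 3-bromo-5-aryl-4-pyranone whose bromine both activates the reacting double bond and leaves as HBr on aromatisation; it comes from a Suzuki coupling of an isoflavone boronate with 3,5-dibromo-4-pyranone.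

Key step: step 9

Remark: the target has no stereocentre and no element of stable axial chirality, so it is a single achiral compound and no stereocontrol is needed.

**Route**

Step 1
Reactants: 1 2-hydroxy-4,6-dimethoxybenzaldehyde
Product: 3 3,5-dimethoxybenzene-1,2-diol, via aryl formate 2 (not isolated)
Conditions: mCPBA, CH2Cl2, 0 °C → rt; then cat. HCl, MeOH, rt, under Ar
Reagents that add atoms: mCPBA, O=C(OO)c1cccc(Cl)c1
Why: In this Dakin-type Baeyer–Villiger oxidation the electron-rich, ortho-hydroxylated aryl group should migrate to oxygen, and acid methanolysis of formate 2 frees the catechol without exposing it to base and air.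

Step 2
Reactants: 3 3,5-dimethoxybenzene-1,2-diol; 4 4-methoxyphenylacetic acid
Product: 6 8-hydroxy-5,7-dimethoxy-3-(4-methoxyphenyl)chromen-4-one, via deoxybenzoin 5 (not isolated)
Conditions: BF3·OEt2 (neat), 85 °C; then DMF, MsCl, 70 °C; aq. HCl work-up
Reagents that add atoms: N,N-dimethylformamide, CN(C)C=O
Why: BF3-mediated Friedel–Crafts acylation should go to C6, the only free position where the new ketone can form a boron chelate with a neighbouring hydroxyl, and Vilsmeier-type formylation of the active methylene followed by closure through that chelated hydroxyl (the only one ortho to the acyl group) gives the isoflavone in a one-pot deoxybenzoin annulation.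

Step 3
Reactants: 6 8-hydroxy-5,7-dimethoxy-3-(4-methoxyphenyl)chromen-4-one; 7 4-bromophenylboronic acid
Product: 8 8-(4-bromophenoxy)-5,7-dimethoxy-3-(4-methoxyphenyl)chromen-4-one
Conditions: Cu(OAc)2 (2 equiv), pyridine, 4 Å MS, CH2Cl2, air, rt
Reagents that add atoms: none
Why: Chan–Lam O-arylation runs at room temperature under weakly basic conditions that should neither open the chromone nor touch the aryl bromide, and it tolerates ortho-substituted phenols.

Step 4
Reactants: 8 8-(4-bromophenoxy)-5,7-dimethoxy-3-(4-methoxyphenyl)chromen-4-one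
Product: 9 5,7-dimethoxy-3-(4-methoxyphenyl)-8-[4-(4,4,5,5-tetramethyl-1,3,2-dioxaborolan-2-yl)phenoxy]chromen-4-one
Conditions: B2pin2, Pd(dppf)Cl2 (cat.), KOAc, dioxane, 85 °C
Reagents that add atoms: bis(pinacolato)diboron, CC1(C)OB(OC1(C)C)B1OC(C)(C)C(C)(C)O1
Why: Miyaura borylation of an aryl bromide with acetate as the only base is compatible with the base-sensitive chromone and the aryl ethers.

Step 5
Reactants: 10 4H-pyran-4-one
Product: 12 3,5-dibromo-4H-pyran-4-one, via tetrabromide 11 (not isolated)
Conditions: Br2 (2.2 equiv), CH2Cl2, 0 °C → rt; then Et3N, 0 °C → rt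
Reagents that add atoms: bromine, BrBr
Why: Bromine should add to each enol ether double bond and triethylamine then removes the acidic α-hydrogen with loss of the acetal-type bromide (addition–elimination α-bromination of a β-alkoxy enone), which restores the pyranone with bromine at C3 and C5.

Step 6
Reactants: 9 5,7-dimethoxy-3-(4-methoxyphenyl)-8-[4-(4,4,5,5-tetramethyl-1,3,2-dioxaborolan-2-yl)phenoxy]chromen-4-one; 12 3,5-dibromo-4H-pyran-4-one
Product: 13 3-bromo-5-[4-[[5,7-dimethoxy-3-(4-methoxyphenyl)-4-oxochromen-8-yl]oxy]phenyl]pyran-4-one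
Conditions: 12 (3 equiv), Pd(dppf)Cl2 (cat.), K3PO4, dioxane/H2O (10:1), 70 °C
Reagents that add atoms: none
Why: Suzuki–Miyaura coupling of an α-bromo-4-pyranone parallels the routine coupling of 3-halochromones, and the excess of the symmetric dibromide should hold double arylation down and leave one C–Br bond for the annulation.

Step 7
Reactants: 14 methyl 4-chloroacetoacetate
Product: 15 methyl 4-chloro-3-(trimethylsilyloxy)but-2-enoate (E/Z mixture)
Conditions: Me3SiCl, Et3N, toluene, rt
Reagents that add atoms: chlorotrimethylsilane, C[Si](C)(C)Cl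
Why: O-silylation of the enolised β-keto ester gives the 3-silyloxy enoate (silyl enol ether formation).

Step 8
Reactants: 15 methyl 4-chloro-3-(trimethylsilyloxy)but-2-enoate
Product: 16 4-chloro-1-methoxy-1,3-bis(trimethylsilyloxy)buta-1,3-diene (mixture of geometric isomers)
Conditions: LDA, THF, −78 °C; then Me3SiCl, −78 °C → rt; non-aqueous work-up
Reagents that add atoms: chlorotrimethylsilane, C[Si](C)(C)Cl
Why: LDA removes the γ-hydrogen at the chloromethyl carbon of the vinylogous ester and the dienolate is trapped on the ester oxygen (bis-silyl dienol ether formation), the low temperature preventing displacement of chloride.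

Step 9
Reactants: 13 3-bromo-5-[4-[[5,7-dimethoxy-3-(4-methoxyphenyl)-4-oxochromen-8-yl]oxy]phenyl]pyran-4-one; 16 4-chloro-1-methoxy-1,3-bis(trimethylsilyloxy)buta-1,3-diene
Product: 18 8-chloro-3-[4-[[5,7-dimethoxy-3-(4-methoxyphenyl)-4-oxochromen-8-yl]oxy]phenyl]-5,7-dihydroxychromen-4-one, via bromo silyl ketal cycloadduct 17 (not isolated)
Conditions: 16 (4 equiv, in portions), PhMe, 100 °C, sealed tube, no Lewis acid; then DBU, 0 °C → rt; then 1 M HCl, THF/MeOH, rt
Reagents that add atoms: none
Why: Proposed new method: the electron-rich diene 16 should add across the C2=C3 bond of the 3-bromo-4-pyranone in a normal-demand, probably asynchronous Diels–Alder reaction in which its nucleophilic chlorinated terminus attacks the β-carbon C2 of the bromoenone (future C8a) and the ketene acetal carbon then bonds to the bromine-bearing C3 (future C4a), so ring A is closed intermolecularly as a [4+2] annulation, equivalent to a Michael addition followed by 6-exo Claisen-type closure of the bromoenolate onto the ketene acetal carbon. DBU should then remove HBr across C4a–C8a of adduct 17 as in the dehydrobromination of α-bromo ketones (or of the monocyclic Michael adduct, as in the conversion of 3-bromoflavanones into flavones, if the path is stepwise), and acid cleaves the silyl groups, the C5 hemiketal loses methanol and the resulting 5,7-dione tautomerises to the aromatic 5,7-diol with chlorine fixed at C8. The closest known reactions are the Diels–Alder–aromatisation of 1,3-bis(silyloxy)dienes with haloquinones and the cycloadditions of siloxydienes to acceptor-substituted chromones and to 2-bromocycloalkenones; a simple 3-bromo-4-pyranone as the dienophile is the untested element. No stereocentre survives, because all four centres of 17 are destroyed on aromatisation. The step needs site selectivity among three enone double bonds (C2=C3 and C5=C6 of the pyranone, C2=C3 of the isoflavone) and head-to-tail regiochemistry: bromine lowers the LUMO of the C2=C3 bond only, the enone polarisation directs the diene terminus to C2, only this adduct can leave the equilibrium irreversibly by loss of bromide, and omitting a Lewis acid keeps the electron-rich isoflavone carbonyl from being activated as a competing acceptor.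

Step 10
Reactants: 18 8-chloro-3-[4-[[5,7-dimethoxy-3-(4-methoxyphenyl)-4-oxochromen-8-yl]oxy]phenyl]-5,7-dihydroxychromen-4-one
Product: 19 Bisoflavolin I, 8-chloro-3-[4-[[5,7-dihydroxy-3-(4-hydroxyphenyl)-4-oxochromen-8-yl]oxy]phenyl]-5,7-dihydroxychromen-4-one
Conditions: BBr3 (excess), CH2Cl2, −78 °C → rt; then MeOH, H2O
Reagents that add atoms: none
Why: BBr3 cleaves aryl methyl ethers by O-complexation and attack of bromide on the methyl group (Lewis acid demethylation), while the diaryl ether, the aryl chloride and both chromone rings should be inert.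

**Compound list**

1 | 2-hydroxy-4,6-dimethoxybenzaldehyde | O=Cc1c(O)cc(OC)cc1OC | starting material
2 | 2-hydroxy-4,6-dimethoxyphenyl formate | O=COc1c(O)cc(OC)cc1OC | intermediate (not isolated)
3 | 3,5-dimethoxybenzene-1,2-diol | Oc1cc(OC)cc(OC)c1O | intermediate
4 | 4-methoxyphenylacetic acid | COc1ccc(CC(=O)O)cc1 | starting material
5 | 1-(2,3-dihydroxy-4,6-dimethoxyphenyl)-2-(4-methoxyphenyl)ethan-1-one | COc1ccc(CC(=O)c2c(O)c(O)c(OC)cc2OC)cc1 | intermediate (not isolated)
6 | 8-hydroxy-5,7-dimethoxy-3-(4-methoxyphenyl)chromen-4-one | COc1ccc(-c2coc3c(O)c(OC)cc(OC)c3c2=O)cc1 | intermediate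
7 | 4-bromophenylboronic acid | OB(O)c1ccc(Br)cc1 | starting material
8 | 8-(4-bromophenoxy)-5,7-dimethoxy-3-(4-methoxyphenyl)chromen-4-one | COc1ccc(-c2coc3c(Oc4ccc(Br)cc4)c(OC)cc(OC)c3c2=O)cc1 | intermediate
9 | 5,7-dimethoxy-3-(4-methoxyphenyl)-8-[4-(4,4,5,5-tetramethyl-1,3,2-dioxaborolan-2-yl)phenoxy]chromen-4-one | COc1ccc(-c2coc3c(Oc4ccc(B5OC(C)(C)C(C)(C)O5)cc4)c(OC)cc(OC)c3c2=O)cc1 | intermediate
10 | 4H-pyran-4-one | O=c1ccocc1 | starting material
11 | 2,3,5,6-tetrabromooxan-4-one (mixture of diastereomers) | O=C1C(Br)C(Br)OC(Br)C1Br | intermediate (not isolated)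
12 | 3,5-dibromo-4H-pyran-4-one | O=c1c(Br)cocc1Br | intermediate
13 | 3-bromo-5-[4-[[5,7-dimethoxy-3-(4-methoxyphenyl)-4-oxochromen-8-yl]oxy]phenyl]pyran-4-one | O=c1c(Br)cocc1-c1ccc(Oc2c(OC)cc(OC)c3c(=O)c(-c4ccc(OC)cc4)coc23)cc1 | intermediate (key-step precursor)
14 | methyl 4-chloroacetoacetate | COC(=O)CC(=O)CCl | starting material
15 | methyl 4-chloro-3-(trimethylsilyloxy)but-2-enoate (E/Z mixture) | COC(=O)C=C(CCl)O[Si](C)(C)C | intermediate
16 | 4-chloro-1-methoxy-1,3-bis(trimethylsilyloxy)buta-1,3-diene (mixture of geometric isomers) | COC(O[Si](C)(C)C)=CC(O[Si](C)(C)C)=CCl | intermediate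
17 | 4a-bromo-8-chloro-3-[4-[[5,7-dimethoxy-3-(4-methoxyphenyl)-4-oxochromen-8-yl]oxy]phenyl]-5-methoxy-5,7-bis(trimethylsilyloxy)-4a,5,8,8a-tetrahydrochromen-4-one (racemic mixture of diastereomers, configuration not defined) | O=C1C(-c2ccc(Oc3c(OC)cc(OC)c4c(=O)c(-c5ccc(OC)cc5)coc34)cc2)=COC2C(Cl)C(O[Si](C)(C)C)=CC(OC)(O[Si](C)(C)C)C12Br | intermediate (not isolated)
18 | 8-chloro-3-[4-[[5,7-dimethoxy-3-(4-methoxyphenyl)-4-oxochromen-8-yl]oxy]phenyl]-5,7-dihydroxychromen-4-one | O=c1c(-c2ccc(Oc3c(OC)cc(OC)c4c(=O)c(-c5ccc(OC)cc5)coc34)cc2)coc2c(Cl)c(O)cc(O)c12 | intermediate (key-step product)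
19 | Bisoflavolin I | O=c1c(-c2ccc(Oc3c(O)cc(O)c4c(=O)c(-c5ccc(O)cc5)coc34)cc2)coc2c(Cl)c(O)cc(O)c12 | target

**Count and risks**

Total steps: 10. Longest linear sequence: 7 steps (steps 1, 2, 3, 4, 6, 9, 10).

Steps most likely to fail:

1. Step 9. The pyranone may not engage the diene before the diene decays thermally, or the first C–C bond may be followed by opening of the pyranone at the oxygen-bearing carbon and reclosure through oxygen instead of carbocyclisation. The fallback uses known chemistry, sets out from boronate 9 and places chlorine through the choice of phenol. Commercial 2-chloro-3,5-dimethoxyphenol is C-acetylated ortho to its hydroxyl (Ac2O, BF3·OEt2, Fries-type acylation) to 1-(3-chloro-2-hydroxy-4,6-dimethoxyphenyl)ethan-1-one F1. F1 is condensed with DMF dimethyl acetal to (E)-1-(3-chloro-2-hydroxy-4,6-dimethoxyphenyl)-3-(dimethylamino)prop-2-en-1-one F2, which iodine cyclises to 8-chloro-3-iodo-5,7-dimethoxychromen-4-one F3. Suzuki coupling of F3 with 9 should give 8-chloro-3-[4-[[5,7-dimethoxy-3-(4-methoxyphenyl)-4-oxochromen-8-yl]oxy]phenyl]-5,7-dimethoxychromen-4-one F4, and BBr3 cleavage of all five methyl ethers comes back to the route at target 19.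

2. Step 2. Acylation may occur at the position between the two methoxy groups, the catechol may be sequestered as an unreactive boron chelate, or it may be lost by oxidation. The fallback sets out from acid 4 and installs the C8 oxygen after the annulation. Commercial 3,5-dimethoxyphenol and 4 give, by the same one-pot BF3·OEt2 then DMF/MsCl procedure, 5,7-dimethoxy-3-(4-methoxyphenyl)chromen-4-one F5. Iodination (NIS, cat. TFA, MeCN) at the position para to the 5-methoxy group should give 8-iodo-5,7-dimethoxy-3-(4-methoxyphenyl)chromen-4-one F6. Miyaura borylation then gives 5,7-dimethoxy-3-(4-methoxyphenyl)-8-(4,4,5,5-tetramethyl-1,3,2-dioxaborolan-2-yl)chromen-4-one F7, and oxidation with sodium perborate comes back to the route at phenol 6.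

3. Step 3. Aryl transfer to the hindered 8-hydroxyl may be slow, so that protodeboronation and homocoupling of the boronic acid consume the reagent. The fallback sets out from phenol 6 and forms the ether by nucleophilic aromatic substitution. Reaction with 1-fluoro-4-nitrobenzene (K2CO3, DMF, 60 °C) should give 5,7-dimethoxy-3-(4-methoxyphenyl)-8-(4-nitrophenoxy)chromen-4-one F8. Reduction with Fe/NH4Cl gives 8-(4-aminophenoxy)-5,7-dimethoxy-3-(4-methoxyphenyl)chromen-4-one F9. Sandmeyer-type borylation (t-BuONO, B2pin2, MeCN) comes back to the route at boronate 9, so that step 4 is not needed.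

**Further compounds**

F1 | step 9 | 1-(3-chloro-2-hydroxy-4,6-dimethoxyphenyl)ethan-1-one | CC(=O)c1c(O)c(Cl)c(OC)cc1OC
F2 | step 9 | (E)-1-(3-chloro-2-hydroxy-4,6-dimethoxyphenyl)-3-(dimethylamino)prop-2-en-1-one | CN(C)/C=C/C(=O)c1c(O)c(Cl)c(OC)cc1OC
F3 | step 9 | 8-chloro-3-iodo-5,7-dimethoxychromen-4-one | COc1cc(OC)c2c(=O)c(I)coc2c1Cl
F4 | step 9 | 8-chloro-3-[4-[[5,7-dimethoxy-3-(4-methoxyphenyl)-4-oxochromen-8-yl]oxy]phenyl]-5,7-dimethoxychromen-4-one | O=c1c(-c2ccc(Oc3c(OC)cc(OC)c4c(=O)c(-c5ccc(OC)cc5)coc34)cc2)coc2c(Cl)c(OC)cc(OC)c12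
F5 | step 2 | 5,7-dimethoxy-3-(4-methoxyphenyl)chromen-4-one | COc1ccc(-c2coc3cc(OC)cc(OC)c3c2=O)cc1
F6 | step 2 | 8-iodo-5,7-dimethoxy-3-(4-methoxyphenyl)chromen-4-one | COc1ccc(-c2coc3c(I)c(OC)cc(OC)c3c2=O)cc1
F7 | step 2 | 5,7-dimethoxy-3-(4-methoxyphenyl)-8-(4,4,5,5-tetramethyl-1,3,2-dioxaborolan-2-yl)chromen-4-one | COc1ccc(-c2coc3c(B4OC(C)(C)C(C)(C)O4)c(OC)cc(OC)c3c2=O)cc1
F8 | step 3 | 5,7-dimethoxy-3-(4-methoxyphenyl)-8-(4-nitrophenoxy)chromen-4-one | COc1ccc(-c2coc3c(Oc4ccc([N+](=O)[O-])cc4)c(OC)cc(OC)c3c2=O)cc1
F9 | step 3 | 8-(4-aminophenoxy)-5,7-dimethoxy-3-(4-methoxyphenyl)chromen-4-one | COc1ccc(-c2coc3c(Oc4ccc(N)cc4)c(OC)cc(OC)c3c2=O)cc1
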